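**Retrosynthetic overview**
1. The target comes from its methylenedioxy ether, (−)-kusunokinin. The catechol is unmasked last with BCl3.
2. The lactone C=O comes from a lactol C–H by hydride-transfer dehydrogenation, and C8 is equilibrated to trans in the same flask.
3. The lactol comes from a γ-hydroxy aldehyde by O9′→C9 hemiacetal closure. This is the only ring-forming event and runs in the order lactol, then lactone, as the plant dehydrogenase does.
4. The hydroxy aldehyde comes from an 8–8′-linked imide/Weinreb amide. One hydride reagent leaves C9′ as CH2OH and C9 as CHO, so the unsymmetrical intermediate can close only one way.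
5. The 8–8′ bond comes from a one-electron oxidative cross-coupling of two different C6–C3 enolates. The oxazolidinone on the catechol half does the job of the dirigent protein and sets C8′.

Assumption: the SMILES is read as the (3R,4R)-trans lactone. Lignan locants are used in the text: C7–C9 is the side chain of the dimethoxyphenyl half and C7′–C9′ that of the catechol half, so C8 is lactone C3 and C8′ is lactone C4.

**Step 1**
Reactants: 1 3-(1,3-benzodioxol-5-yl)propanoic acid; 2 (S)-4-benzyl-1,3-oxazolidin-2-one
Product: 3 (S)-3-[3-(1,3-benzodioxol-5-yl)propanoyl]-4-benzyl-1,3-oxazolidin-2-one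
Conditions: DCC, DMAP (cat.), CH2Cl2, 0 °C → rt
Reagents that add atoms: none
Why: Steglich-type carbodiimide N-acylation works well for unhindered 3-arylpropanoic acids and leaves the auxiliary stereocentre untouched.

**Step 2**
Reactants: 4 3-(3,4-dimethoxyphenyl)propanoic acid
Product: 5 3-(3,4-dimethoxyphenyl)-N-methoxy-N-methylpropanamide
Conditions: MeNHOMe·HCl, Et3N, DCC, DMAP (cat.), CH2Cl2, 0 °C → rt
Reagents that add atoms: N,O-dimethylhydroxylamine hydrochloride (CNOC.Cl)
Why: This is a routine carbodiimide amide coupling (Weinreb amide synthesis); it creates no stereocentre and installs the group that will later stop hydride reduction at the aldehyde level.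

**Step 3**
Reactants: 3 imide of the benzodioxole half; 5 Weinreb amide of the dimethoxyphenyl half (1.5 equiv)
Product: 8 (3R)-4-[(4S)-4-benzyl-2-oxo-1,3-oxazolidin-3-yl]-3-(1,3-benzodioxol-5-ylmethyl)-2-(3,4-dimethoxybenzyl)-N-methoxy-N-methyl-4-oxobutanamide (C2 epimer mixture), via imide lithium enolate 6 (not isolated), via amide lithium enolate 7 (not isolated)
Conditions: LiN(iPr)2 (2.6 equiv), THF, −78 °C, 30 min; Fe(acac)3 (2.2 equiv), −78 °C → rt
Reagents that add atoms: none
Why: In this oxidative enolate heterocoupling, trivalent iron oxidises the more electron-rich amide enolate first and its C8 radical is captured by the less oxidisable chelated Z-enolate of the imide on the face opposite the auxiliary benzyl group; this sets C8′ as R (minor C8′ epimers are diastereomers and are removed by chromatography here), while C8 forms as a mixture that step 5 corrects.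

**Step 4**
Reactants: 8 coupled imide/Weinreb amide
Product: 10 (4R)-4-(1,3-benzodioxol-5-ylmethyl)-3-(3,4-dimethoxybenzyl)oxolan-2-ol (lactol; mixture at C2 and C3), via open hydroxy aldehyde 9 (not isolated)
Conditions: LiAlH4 (3 equiv), THF, −78 → −10 °C (8 added to the hydride); then H2O, 0 °C
Reagents that add atoms: none
Why: Reductive auxiliary cleavage and Weinreb aldehyde synthesis run in one flask, so the imide carbonyl goes to CH2OH without touching C8′ while the N-methoxy-N-methylamide stays at the aldehyde level until the quench; the γ-hydroxy aldehyde then closes spontaneously to the five-membered hemiacetal, with no new controlled stereocentre and with the ring oxygen necessarily on C9′.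

**Step 5**
Reactants: 10 lactol
Product: 12 (−)-kusunokinin = (3R,4R)-4-(1,3-benzodioxol-5-ylmethyl)-3-(3,4-dimethoxybenzyl)oxolan-2-one, via cis-lactone 11 (not isolated)
Conditions: [Cp*IrCl2]2 (2 mol %), K2CO3 (10 mol %), acetone, 40 °C; then DBU (0.5 equiv), rt → 40 °C
Reagents that add atoms: none
Why: Oppenauer-type transfer dehydrogenation moves the lactol C–H hydride to acetone, as the cofactor does in the enzyme; DBU then enolises C3 and drains all four lactol diastereomers into the more stable trans-3,4-dibenzyl lactone, so C3 becomes R under thermodynamic control from the fixed, non-acidic C4 centre.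

**Step 6**
Reactants: 12 (−)-kusunokinin
Product: 13 (3R,4R)-4-(3,4-dihydroxybenzyl)-3-(3,4-dimethoxybenzyl)oxolan-2-one (target)
Conditions: BCl3 (3 equiv), CH2Cl2, −78 → −20 °C; then H2O, rt
Reagents that add atoms: none
Why: In this Lewis-acid acetal cleavage the O–CH2–O carbon ionises far more easily than an aryl methyl ether, so BCl3 opens the methylenedioxy ring selectively at low temperature; the acidic medium cannot epimerise the already thermodynamic trans lactone.

**Compound list**
1 | 3-(1,3-benzodioxol-5-yl)propanoic acid | OC(=O)CCc1ccc2OCOc2c1 | starting material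
2 | (S)-4-benzyl-1,3-oxazolidin-2-one | O=C1N[C@@H](Cc2ccccc2)CO1 | starting material
3 | (S)-3-[3-(1,3-benzodioxol-5-yl)propanoyl]-4-benzyl-1,3-oxazolidin-2-one | O=C(CCc1ccc2OCOc2c1)N1C(=O)OC[C@@H]1Cc1ccccc1 | intermediate
4 | 3-(3,4-dimethoxyphenyl)propanoic acid | COc1ccc(CCC(=O)O)cc1OC | starting material
5 | 3-(3,4-dimethoxyphenyl)-N-methoxy-N-methylpropanamide | COc1ccc(CCC(=O)N(C)OC)cc1OC | intermediate
6 | lithium (Z)-enolate of 3 (not isolated) | [Li]O/C(=C\Cc1ccc2OCOc2c1)N1C(=O)OC[C@@H]1Cc1ccccc1 | intermediate
7 | lithium (Z)-enolate of 5 (not isolated) | [Li]O/C(=C\Cc1ccc(OC)c(OC)c1)N(C)OC | intermediate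
8 | (3R)-8–8′-coupled imide/Weinreb amide, C2 epimer mixture | COc1ccc(CC(C(=O)N(C)OC)[C@@H](Cc2ccc3OCOc3c2)C(=O)N2C(=O)OC[C@@H]2Cc2ccccc2)cc1OC | intermediate
9 | (3R)-3-(1,3-benzodioxol-5-ylmethyl)-2-(3,4-dimethoxybenzyl)-4-hydroxybutanal, C2 epimer mixture (not isolated) | COc1ccc(CC(C=O)[C@H](CO)Cc2ccc3OCOc3c2)cc1OC | intermediate
10 | (4R)-4-(1,3-benzodioxol-5-ylmethyl)-3-(3,4-dimethoxybenzyl)oxolan-2-ol, mixture at C2 and C3 | COc1ccc(CC2C(O)OC[C@@H]2Cc2ccc3OCOc3c2)cc1OC | intermediate
11 | (3S,4R)-cis-lactone, the C3 epimer of 12 (not isolated) | COc1ccc(C[C@@H]2C(=O)OC[C@@H]2Cc2ccc3OCOc3c2)cc1OC | intermediate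
12 | (−)-kusunokinin, (3R,4R)-trans-lactone | COc1ccc(C[C@H]2C(=O)OC[C@@H]2Cc2ccc3OCOc3c2)cc1OC | intermediate
13 | (3R,4R)-4-(3,4-dihydroxybenzyl)-3-(3,4-dimethoxybenzyl)oxolan-2-one | COc1ccc(C[C@H]2C(=O)OC[C@@H]2Cc2ccc(O)c(O)c2)cc1OC | target

**Step count**
Total steps: 6. Longest linear sequence: 5 (steps 1, 3, 4, 5, 6).

**Steps most likely to fail**

Step 3 is the riskiest. The two enolates are sterically almost identical, so homodimers compete with the cross product. The Weinreb enolate is fragile, and facial selectivity in a radical capture is lower than in an alkylation. The fallback sets out from 5, uses 3 unchanged, and comes back at 8. Amide 5 is enolised with LiN(iPr)2 and quenched with I2 to give racemic 2-iodo-3-(3,4-dimethoxyphenyl)-N-methoxy-N-methylpropanamide F1. The sodium enolate of 3 (NaN(SiMe3)2, THF, −78 °C) then displaces iodide from F1 in a two-electron alkylation. Cross-selectivity is built in because only one partner is ever a nucleophile. C8′ is again set by the auxiliary, and the C8 mixture is still harmless.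

Step 4 has two hazards. Hydride may attack the ring carbonyl of the hindered imide. The new C9′ alkoxide may also lactonise onto the amide before it is reduced, which leads on to the 1,4-diol and loses the regiochemical information. The fallback sets out from 8 and comes back at 10 by splitting the task between two orthogonal reagents. LiBH4 with one equivalent of H2O in Et2O at 0 °C cleaves only the imide and gives (3R)-3-(1,3-benzodioxol-5-ylmethyl)-2-(3,4-dimethoxybenzyl)-4-hydroxy-N-methoxy-N-methylbutanamide F2, which is isolated. iBu2AlH (2.2 equiv, CH2Cl2, −78 °C) then takes the amide of F2 to the aldehyde level, and the quench delivers lactol 10.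

Step 6 may suffer partial demethylation of the vicinal dimethoxy ring, and BCl3 is also tied up by the lactone carbonyl. The fallback sets out from 12 and comes back at 13 by an oxidative rather than a Lewis-acidic cleavage. Pb(OAc)4 in benzene at 50 °C acetoxylates only the O–CH2–O carbon and gives the 2-acetoxy-1,3-benzodioxole derivative of kusunokinin F3. Dilute aqueous acetic acid at rt hydrolyses this orthoformate-type centre to the catechol 13, and the methyl ethers are never at risk.

**Further compounds**
F1 | step 3 | 2-iodo-3-(3,4-dimethoxyphenyl)-N-methoxy-N-methylpropanamide (racemic) | COc1ccc(CC(I)C(=O)N(C)OC)cc1OC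
F2 | step 4 | (3R)-3-(1,3-benzodioxol-5-ylmethyl)-2-(3,4-dimethoxybenzyl)-4-hydroxy-N-methoxy-N-methylbutanamide (C2 epimer mixture) | COc1ccc(CC(C(=O)N(C)OC)[C@H](CO)Cc2ccc3OCOc3c2)cc1OC
F3 | step 6 | (3R,4R)-4-[(2-acetoxy-1,3-benzodioxol-5-yl)methyl]-3-(3,4-dimethoxybenzyl)oxolan-2-one (mixture at the acetal carbon) | COc1ccc(C[C@H]2C(=O)OC[C@@H]2Cc2ccc3OC(OC(C)=O)Oc3c2)cc1OC
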